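All runs stem from a simulated flask with made-up constants; noise was put on by code.

Start from 19%: north's reading of J at 2.50 min, with the temperature, G and time of autumn, on a Z charge of 0.059 M against autumn's 0.10 M.

| setting | south | north | south-east | winter | autumn |
|---|---|---|---|---|---|
| Z | 0.034 M (fed, over 15 s) | 0.059 M (fed, over 15 s) | 0.11 M (fed, over 15 s) | 0.030 M | 0.10 M (fed, over 15 s) |
| G | 0.20 mM | 0.20 mM | 0.20 mM | 0.20 mM | 0.20 mM |
| temperature | 95 °C | 110 °C | 95 °C | 110 °C | 110 °C |
| remark | run made earlier | run made earlier | run made earlier | everything together at the start |  |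
| time |  |  |  | 1.2 min | 2.5 min |

| run | time / min | J / % |
|---|---|---|
| south | 1.33 | 3 |
| south | 3.00 | 8 |
| south | 4.00 | 14 |
| south | 5.00 | 22 |
| north | 0.333 | 0 |
| north | 0.833 | 4 |
| north | 1.50 | 12 |
| north | 2.50 | 19 |
| south-east | 0.417 | 0 |
| south-east | 1.00 | 1 |
| south-east | 2.00 | 7 |
| south-east | 5.00 | 17 |

(standard deviation of a reading: 1.5 percentage points)

- the numbers in the tables scatter by 1.5 percentage points (one standard deviation)
- a reading or a percentage of J counts all its forms, free or not

- which one finishes higher in amount of J, in percent of the Z charged ("neither" within 2 percentage points) (winter / autumn / neither)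
- amount of J at the end, in percent of the Z charged, winter
- amount of J at the end, in percent of the Z charged, autumn

1. Take percent of the charge as the large term, the pseudo-first-order picture, and reckon the effect of [Z] as a small correction.
2. Read that correction from the 95 °C pair, whose charges differ by a factor 3.24. At 5.00 min, south stands 5 percentage points above south-east, which gives 4.3 points per factor e.
3. Carry this to 110 °C unchanged. Autumn lies 0.528 natural-log units above north, so the first estimate for autumn is 16.7%.
4. Reforge the weak link, which is one pair of readings with a scatter of 1.5 points each. Interpolate south-east linearly to south's times. The gaps at 3.00 min and 4.00 min are −2.3 points and 0.33 points, so their mean with the gap at 5.00 min is 1 point, less than the scatter of one reading.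
5. Define the charge shift, the points of J percent lost per factor e of Z charge at equal time, temperature and G, here as read from these scattered runs: 0.85 points.
6. Commit for autumn to 18.6%.
7. For winter, interpolate north to 1.2 min, leave the 15 s feed aside, and add the shift. This gives 8.98%, so my reckoning puts autumn higher than winter.

The forecast says autumn, with winter at 6% (3% to 10%) and autumn at 18% (12% to 25%). Its ground for winter: “Winter is dilute and short, so it stays in the lag”. My winter figure stands higher than the forecast's.

The flasks give autumn: winter 7.50%, autumn 18.8%.

    Z + J ⇌ X, settled at all times (K = 120 M⁻¹, ΔH = 5.00 kJ mol⁻¹)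
    Q → D + J (k = 6.70 s⁻¹, Ea = 75.0 kJ mol⁻¹)
    G → D (k = 0.0150 s⁻¹, Ea = 99.0 kJ mol⁻¹)
    Z + D ⇌ Q (K = 2.90 M⁻¹, k = 72.0 M⁻¹ s⁻¹, Ea = 38.0 kJ mol⁻¹, ΔH = −57.0 kJ mol⁻¹)
    (constants at 110 °C)

Now read autumn at 4.0 min: extend north's last slope and subtract the charge shift over the step from north to autumn, 0.45 points, which gives 29.1%. That neighbouring flask gives 31.0%.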